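The rate constants were chosen freely; the result is computed.

The substrate gives target directly, but it also crosses slowly to the other conformer, which can return, fall to the isomer of the product, or slip to the third conformer and on to the third product. Substrate and target also meet to give side product.

    other conformer → isomer of the product (k1 = 9.0 × 10⁻⁴ s⁻¹)
    third conformer → third product (k2 = 0.0012 s⁻¹)
    substrate ⇌ other conformer (K3 = 0.30, k3 = 5.3 × 10⁻⁵ s⁻¹)
    other conformer ⇌ third conformer (K4 = 4.4, k4 = 5.6 × 10⁻⁵ s⁻¹)
    substrate → target (k5 = 6.3 × 10⁻⁴ s⁻¹)
    substrate + target → side product (k6 = 8.5 × 10⁻⁵ M⁻¹ s⁻¹)

substrate 0.20 M; other conformer 0.100 M; time 6.0 h

- at 6.0 h, what has stopped the reaction, if anything has (other conformer counts as not reacted) (all of the substrate has reacted / it is still moving / forward and back rates have come level)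
- target at 6.0 h, in percent of the substrate and other conformer together charged

- in percentages every species weighs as the substrate in it: one side product counts as two
- in a conversion other conformer counts as not yet reacted; third conformer counts as reacted
- the reaction counts as stopped when no species that holds the substrate and other conformer together changes by six tenths of a point or more over the second half of the time
- run time (flask): 6.0 h

By hand, the exchange comes first. Substrate and other conformer relax towards each other with a half-life of 0.838 h, which is slower than the fall of the substrate (0.282 h) or of the other conformer (0.170 h). This is kinetic control, so the flask is reckoned from its charge. The run lasts 21.3 substrate half-lives, which gives: all of the substrate has reacted.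

Substrate leaves for target with share 0.922. Other conformer returns with share 0.156, counting the third conformer as lost, since it runs on faster than it comes back. Following the loop, the target worth of the substrate, the fraction of it ending as target with the side reaction set aside, is 0.934. That of the other conformer is 0.146. Weighted by the charge, of which substrate is the fraction 0.667, target stands at 67.1%.

Each side event costs one target plus one substrate's worth. Substrate decaying exponentially, with target rising as its complement, gives events amounting to 0.765% of the charge, so the committed figure is 65.6%. The weak link is the use of the charged substrate: returned substrate passes through as well. The amount passing is 72.7% of the charge, more than the charged fraction. The reckoned events rise to 0.911%, and the reckoned target falls to 65.3%.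

The forecast says all of the substrate has reacted and puts target at 65.4%, within 64% to 66.5%, much the same as the reforged figure, on the grounds that “the drains are irreversible, so this is completion rather than equilibrium”.

The simulation gives all of the substrate has reacted, with 0% substrate left, and target at 65.4%.

The low worth of the other conformer, 0.146, is mainly the work of its path to the isomer of the product: with that path struck out, target rises from 65.4% to 86.7%, which is 62% of what is missing. With 0.40 M of other conformer, the neighbour flask should give 40.8% before the side reaction's trim. That neighbour gives 39.6%.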